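The easy step is a subtraction, and it is done on the charge before anything is read from the curves.

- beta: solid substrate 0.10 M; protic impurity 0.010 M; the very flask that is asked about, followed so far
- flask: solid substrate 0.10 M; protic impurity 0.0100 M; time 8.0 h

beta run (percent of the solid substrate charged)

| time / h | solid substrate / % | target / % |
|---|---|---|
| 0.200 | 43 | 16 |
| 0.333 | 17 | 35 |
| 0.667 | 0 | 59 |
| 1.33 | 1 | 68 |
| 2.50 | 1 | 68 |

(standard deviation of a reading: 1.5 percentage points)

- given per volume of solution although it is solid: solid substrate
- the earlier runs were read with a standard deviation of 1.5 percentage points
- at the start none of the solid substrate is in solution
- what has only dissolved of solid substrate counts as not reacted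
- the reaction counts as stopped when no species that holds the solid substrate changes by six tenths of a point or more over the second half of the time

- which holds at 8.0 h: what has brought the reaction to rest, or that it has not come to rest (for what has run out or reacted, a solid counts together with what of it has only dissolved) (all of the solid substrate has reacted / forward and back rates have come level / it is still moving)
- part of the solid substrate that has turned into other species by 8.0 h (what has only dissolved does not count)
- the target standing at 8.0 h, as a percentage of the solid substrate charged
- the isomer of the product standing at 8.0 h, as a percentage of the solid substrate charged

In this flask the protic impurity, at 0.0100 M, stands lower than the solid substrate at 0.10 M, so it is the limiting reagent of any one-for-one loss. The fraction of the charge left after such a loss, 90.0% here, is the free share.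

The bracket follows from it. If the protic impurity does take substrate one for one, the estimate from above puts the ceiling of the target in this flask at 90.0%; from below stand the readings of 68% at 1.33 h and 68% at 2.50 h, each with a scatter of 1.5 percentage points. The same subtraction tightens the isomer: taking the last target and solid readings from the free share leaves 21.0%, with zero as the floor, and whatever has dissolved without reacting shares that room. The reckoning here therefore commits to a target near the readings and an isomer below that figure.

The forecast states the end as "all of the solid substrate has reacted", with conversion 99.5%, target 68% and isomer 31%, and says “The isomer is the only listed species that can hold it”; its target sits on the lower edge of the bracket, and its isomer is higher than the figure reckoned here.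

The flask ends as "forward and back rates have come level", with conversion 94.0%, target 72.5% and isomer 11.5%.

    starting material ⇌ target (K = 12.0, k = 0.00168 /s)
    starting material ⇌ isomer of the product (K = 1.90, k = 7.60 × 10⁻⁴ /s)
    starting material + protic impurity → quenched substrate (k = 1.10 /M/s)
    solid substrate ⇌ starting material, rate k4*(cs4 - [starting material]) while solid is left; crystals form when [starting material] > cs4 (solubility = 43.0 mM, k = 0.00285 /s)

At 8.00 h this flask also holds 6.04% starting material, the dissolved substrate, which brings the three forms to 90.0%, the free share, beside 10.0% quenched substrate and 0% protic impurity. The target is 0.805 of that share. The neighbouring flask, charged with 0.040 M protic impurity, has a free share of 60.0%, and the same ratio gives 48.3% target. That flask stands at 48.3% target, with 40.0% quenched substrate.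

Readings and results were generated by integration for substances that don't exist.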